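**Retrosynthetic overview**
- Ten-membered carbocycle (formed last): ring-closing metathesis at C2=C3 between a vinyl oxirane and the terminal (Z)-diene of an open triene ester.
- C8 ester: Mitsunobu acylation with inversion, using (2S,3R)-2,3-dimethyloxirane-2-carboxylic acid (Sharpless epoxidation of tiglyl alcohol, then oxidation).
- Key C7–C8 bond: intermolecular zinc Barbier allylation of a β,γ-epoxy aldehyde with a (5R)-3-(bromomethyl)butenolide; this also delivers the trans α-methylene γ-lactone.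
- Bromobutenolide from a (Z)-dienal by asymmetric alkynylation, trans-hydroalumination/iodination and carbonylative lactonisation; epoxy aldehyde by carboalumination, Sharpless epoxidation and Wittig methylenation.
- Ring order: butenolide (γ-lactone), then the two oxiranes in their own fragments, then the carbocycle.

Assumption: positions are labelled with germacrane numbering (C1/C10 oxirane, C2=C3 and C4=C5 ring alkenes, C6 lactone carbinol, C7, C8 ester carbinol, C11–C13 acrylate unit); the target is read as 1R,6R,7R,8R,10R,2Z,4Z with a (2S,3R) ester; 1, 4, 12 and 21 are purchased.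

**Fragment A: bromobutenolide 11 (C3–C7, C11–C13, C15)**

Step 1
Reactants: 1 (2Z)-3-methylpent-2-en-4-yn-1-ol
Product: 2 (2Z)-3-methylpenta-2,4-dien-1-ol
Conditions: H2 (1 atm, 1.0 equiv uptake), Pd/CaCO3 poisoned with Pb(OAc)2 (Lindlar catalyst), quinoline, EtOAc/hexane, 0 °C
Reagents that add atoms: none
Why: Lindlar semihydrogenation stops at the alkene for the terminal alkyne (quinoline suppresses over-reduction) and leaves the (Z)-trisubstituted C4=C5 geometry untouched.

Step 2
Reactants: 2 (2Z)-3-methylpenta-2,4-dien-1-ol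
Product: 3 (2Z)-3-methylpenta-2,4-dienal
Conditions: activated MnO2 (15 equiv), CH2Cl2, 0 °C to rt, dark; filtered, solvent exchanged to toluene, used at once
Reagents that add atoms: none
Why: MnO2 allylic oxidation is neutral and selective for the allylic alcohol, so the (Z)-enal is obtained without Z/E isomerisation.

Step 3
Reactants: 3 (2Z)-3-methylpenta-2,4-dienal; 4 tert-butyldimethyl(prop-2-yn-1-yloxy)silane
Product: 6 (4R,5Z)-1-[(tert-butyldimethylsilyl)oxy]-6-methylocta-5,7-dien-2-yn-4-ol, via alkynyl(methyl)zinc 5 (not isolated)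
Conditions: 4 (3 equiv), Me2Zn (3 equiv), (S,S)-ProPhenol (20 mol %), Ph3P=O (40 mol %), toluene, 0–4 °C, 36 h; aq. work-up
Reagents that add atoms: none
Why: Zinc–ProPhenol asymmetric alkynylation (1,2-addition of alkynylzinc 5) in which the dinuclear zinc complex of the (S,S)-ligand shields one enal face to give the 4R carbinol (future C6); the sense is recalled from aryl and alkenyl aldehyde examples and is confirmed by Mosher ester analysis, the (R,R)-ligand giving the antipode.

Step 4
Reactants: 6 (4R,5Z)-1-[(tert-butyldimethylsilyl)oxy]-6-methylocta-5,7-dien-2-yn-4-ol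
Product: 8 (2Z,4R,5Z)-1-[(tert-butyldimethylsilyl)oxy]-2-iodo-6-methylocta-2,5,7-trien-4-ol, via cyclic vinylalanate 7 (not isolated)
Conditions: NaAlH2(OCH2CH2OMe)2 (Red-Al, 2.0 equiv), THF, 0 °C to rt; then I2 (1.5 equiv), THF, −78 °C; aq. work-up
Reagents that add atoms: iodine II
Why: Hydroxyl-directed trans-hydroalumination (hydride to C3, aluminium on C2 inside a five-membered alanate) followed by iododealumination with retention gives the (2Z)-vinyl iodide with iodine cis to the carbinol; the stereocentre is untouched.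

Step 5
Reactants: 8 (2Z,4R,5Z)-1-[(tert-butyldimethylsilyl)oxy]-2-iodo-6-methylocta-2,5,7-trien-4-ol
Product: 9 (5R)-3-{[(tert-butyldimethylsilyl)oxy]methyl}-5-[(1Z)-2-methylbuta-1,3-dien-1-yl]furan-2(5H)-one
Conditions: CO (1 atm), Pd(PPh3)4 (5 mol %), NaHCO3 (2 equiv), DMF, 40 °C
Reagents that add atoms: carbon monoxide [C-]#[O+]
Why: Palladium-catalysed carbonylative lactonisation (oxidative addition to C–I, CO insertion, capture of the acylpalladium by the cis hydroxyl) closes the butenolide, and NaHCO3 is too weak a base to epimerise the γ-position.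

Step 6
Reactants: 9 (5R)-3-{[(tert-butyldimethylsilyl)oxy]methyl}-5-[(1Z)-2-methylbuta-1,3-dien-1-yl]furan-2(5H)-one
Product: 10 (5R)-3-(hydroxymethyl)-5-[(1Z)-2-methylbuta-1,3-dien-1-yl]furan-2(5H)-one
Conditions: HF·pyridine, pyridine, THF, 0 °C
Reagents that add atoms: none
Why: Fluoride desilylation under buffered, non-basic conditions removes the primary TBS ether without touching the base-sensitive γ-position or the diene.

Step 7
Reactants: 10 (5R)-3-(hydroxymethyl)-5-[(1Z)-2-methylbuta-1,3-dien-1-yl]furan-2(5H)-one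
Product: 11 (5R)-3-(bromomethyl)-5-[(1Z)-2-methylbuta-1,3-dien-1-yl]furan-2(5H)-one
Conditions: CBr4 (1.3 equiv), PPh3 (1.3 equiv), CH2Cl2, 0 °C, 30 min
Reagents that add atoms: carbon tetrabromide BrC(Br)(Br)Br
Why: Appel bromination converts the primary allylic alcohol into the bromide under neutral conditions by SN2 displacement of the alkoxyphosphonium.

**Fragment B: epoxy aldehyde 20 (C8–C10, C14, C1, C2)**

Step 8
Reactants: 12 tert-butyl(but-3-yn-1-yloxy)dimethylsilane
Product: 15 (2E)-5-[(tert-butyldimethylsilyl)oxy]-3-methylpent-2-en-1-ol, via vinylalane 13 (not isolated), via lithium vinylalanate 14 (not isolated)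
Conditions: Me3Al (2.5 equiv), Cp2ZrCl2 (25 mol %), CH2Cl2, 0 °C to rt; volatiles removed; n-BuLi (1.1 equiv), THF/hexane, −78 °C; (CH2O)n, −78 °C to rt; aq. work-up
Reagents that add atoms: trimethylaluminium C[Al](C)C; formaldehyde (from paraformaldehyde) C=O
Why: Negishi zirconium-catalysed carboalumination adds Me and Al syn with Al on the terminal carbon, and the derived alanate is hydroxymethylated by formaldehyde with retention, giving the (E)-trisubstituted allylic alcohol.

Step 9
Reactants: 15 (2E)-5-[(tert-butyldimethylsilyl)oxy]-3-methylpent-2-en-1-ol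
Product: 16 [(2R,3R)-3-{2-[(tert-butyldimethylsilyl)oxy]ethyl}-3-methyloxiran-2-yl]methanol
Conditions: Ti(OiPr)4 (10 mol %), D-(−)-diethyl tartrate (12 mol %), t-BuOOH (2 equiv, anhydrous), 4 Å MS, CH2Cl2, −20 °C
Reagents that add atoms: tert-butyl hydroperoxide CC(C)(C)OO
Why: Sharpless asymmetric epoxidation with D-(−)-tartrate delivers oxygen to the face that gives the (2R,3R)-epoxy alcohol (future C1 R, C10 R), the E alkene translating into the trans oxirane.

Step 10
Reactants: 16 [(2R,3R)-3-{2-[(tert-butyldimethylsilyl)oxy]ethyl}-3-methyloxiran-2-yl]methanol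
Product: 17 (2S,3R)-3-{2-[(tert-butyldimethylsilyl)oxy]ethyl}-3-methyloxirane-2-carbaldehyde
Conditions: TEMPO (10 mol %), PhI(OAc)2 (1.1 equiv), CH2Cl2, rt
Reagents that add atoms: none
Why: TEMPO/PhI(OAc)2 (oxoammonium) oxidation takes the primary alcohol to the aldehyde without over-oxidation or oxirane opening (the descriptor at C2 changes only through priority).

Step 11
Reactants: 17 (2S,3R)-3-{2-[(tert-butyldimethylsilyl)oxy]ethyl}-3-methyloxirane-2-carbaldehyde
Product: 18 tert-butyl{2-[(2R,3R)-3-ethenyl-2-methyloxiran-2-yl]ethoxy}dimethylsilane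
Conditions: Ph3PCH3Br (1.5 equiv), KN(SiMe3)2 (1.4 equiv), THF, 0 °C; then 17, −78 °C to 0 °C
Reagents that add atoms: methyltriphenylphosphonium bromide C[P+](c1ccccc1)(c1ccccc1)c1ccccc1.[Br-]
Why: Wittig methylenation with the non-stabilised ylide is fast at low temperature and the oxirane α-carbon cannot epimerise, so the vinyl oxirane forms cleanly.

Step 12
Reactants: 18 tert-butyl{2-[(2R,3R)-3-ethenyl-2-methyloxiran-2-yl]ethoxy}dimethylsilane
Product: 19 2-[(2R,3R)-3-ethenyl-2-methyloxiran-2-yl]ethan-1-ol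
Conditions: Bu4NF (1.2 equiv), THF, 0 °C to rt
Reagents that add atoms: none
Why: Fluoride-mediated desilylation; the vinyl oxirane is inert to Bu4NF.

Step 13
Reactants: 19 2-[(2R,3R)-3-ethenyl-2-methyloxiran-2-yl]ethan-1-ol
Product: 20 [(2R,3R)-3-ethenyl-2-methyloxiran-2-yl]acetaldehyde
Conditions: TEMPO (10 mol %), PhI(OAc)2 (1.1 equiv), CH2Cl2, 0 °C to rt; short silica plug, used at once
Reagents that add atoms: none
Why: Oxoammonium oxidation under non-basic conditions gives the β,γ-epoxy aldehyde, which is used immediately to avoid β-elimination of the oxirane.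

**Fragment C: epoxy acid 24**

Step 14
Reactants: 21 (2E)-2-methylbut-2-en-1-ol
Product: 22 [(2R,3R)-2,3-dimethyloxiran-2-yl]methanol
Conditions: Ti(OiPr)4 (10 mol %), D-(−)-diethyl tartrate (12 mol %), t-BuOOH (2 equiv, anhydrous), 4 Å MS, CH2Cl2, −20 °C; distillation
Reagents that add atoms: tert-butyl hydroperoxide CC(C)(C)OO
Why: Sharpless asymmetric epoxidation with D-(−)-tartrate gives the (2R,3R)-epoxy alcohol, fixing both stereocentres of the later ester (the E alkene gives the oxirane with the two methyl groups cis).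

Step 15
Reactants: 22 [(2R,3R)-2,3-dimethyloxiran-2-yl]methanol
Product: 24 (2S,3R)-2,3-dimethyloxirane-2-carboxylic acid, via epoxy aldehyde 23 (not isolated)
Conditions: TEMPO (20 mol %), PhI(OAc)2 (2.2 equiv), MeCN/H2O (1:1), rt
Reagents that add atoms: water O
Why: Oxoammonium oxidation in aqueous acetonitrile carries the alcohol through the aldehyde hydrate to the acid without touching the stereocentres (C2 becomes S only through priority).

**Fragment union and endgame**

Step 16
Reactants: 11 (5R)-3-(bromomethyl)-5-[(1Z)-2-methylbuta-1,3-dien-1-yl]furan-2(5H)-one; 20 [(2R,3R)-3-ethenyl-2-methyloxiran-2-yl]acetaldehyde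
Product: 26 (4R,5R)-4-{(1S)-2-[(2R,3R)-3-ethenyl-2-methyloxiran-2-yl]-1-hydroxyethyl}-3-methylidene-5-[(1Z)-2-methylbuta-1,3-dien-1-yl]oxolan-2-one, via allylzinc bromide 25 (not isolated)
Conditions: Zn dust (3 equiv), THF/sat. aq. NH4Cl (2:1), 0 °C to rt; 11 (1.0 equiv), 20 (1.5 equiv); minor C8 epimer removed by chromatography
Reagents that add atoms: none
Why: Zinc Barbier carbonyl allylation in which allylzinc 25 reacts through its ring γ-carbon anti to the C6 dienyl group (C7 R, trans lactone) in a chair six-membered transition state with the aldehyde chain equatorial (C8 S), forming the C7–C8 bond and the α-methylene lactone at once.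

Step 17
Reactants: 26 (4R,5R)-4-{(1S)-2-[(2R,3R)-3-ethenyl-2-methyloxiran-2-yl]-1-hydroxyethyl}-3-methylidene-5-[(1Z)-2-methylbuta-1,3-dien-1-yl]oxolan-2-one; 24 (2S,3R)-2,3-dimethyloxirane-2-carboxylic acid
Product: 27 (1R)-2-[(2R,3R)-3-ethenyl-2-methyloxiran-2-yl]-1-{(2R,3R)-4-methylidene-2-[(1Z)-2-methylbuta-1,3-dien-1-yl]-5-oxooxolan-3-yl}ethyl (2S,3R)-2,3-dimethyloxirane-2-carboxylate
Conditions: PPh3 (3 equiv), diisopropyl azodicarboxylate (3 equiv), 24 (3 equiv), toluene, 0 °C to rt
Reagents that add atoms: none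
Why: Mitsunobu esterification, in which SN2 displacement of the alkoxyphosphonium by the carboxylate of 24 inverts C8 from S to the required R while acylating it in the same operation.

Step 18
Reactants: 27 (1R)-2-[(2R,3R)-3-ethenyl-2-methyloxiran-2-yl]-1-{(2R,3R)-4-methylidene-2-[(1Z)-2-methylbuta-1,3-dien-1-yl]-5-oxooxolan-3-yl}ethyl (2S,3R)-2,3-dimethyloxirane-2-carboxylate
Product: 28 CNP0122107.1 = (1R,6R,7R,8R,10R,2Z,4Z)-1,10-epoxy-8-{[(2S,3R)-2,3-dimethyloxirane-2-carbonyl]oxy}germacra-2,4,11(13)-trien-12,6-olide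
Conditions: second-generation Grubbs catalyst (15 mol %, in portions), 1,4-benzoquinone (30 mol %), degassed toluene (0.5 mM), 80 °C
Reagents that add atoms: none
Why: Ring-closing olefin metathesis joins the vinyl oxirane and diene termini with loss of ethylene; closure onto the α-methylene group would need a bridgehead alkene or a trans-oxirane in a seven-membered ring, and the ten-membered ring is expected to take the new C2=C3 alkene as Z.

**Compound list**
1 | (2Z)-3-methylpent-2-en-4-yn-1-ol | C#C/C(C)=C\CO | starting material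
2 | (2Z)-3-methylpenta-2,4-dien-1-ol | C=C/C(C)=C\CO | intermediate
3 | (2Z)-3-methylpenta-2,4-dienal | C=C/C(C)=C\C=O | intermediate
4 | tert-butyldimethyl(prop-2-yn-1-yloxy)silane | C#CCO[Si](C)(C)C(C)(C)C | starting material
5 | methyl{3-[(tert-butyldimethylsilyl)oxy]prop-1-yn-1-yl}zinc | C[Zn]C#CCO[Si](C)(C)C(C)(C)C | intermediate
6 | (4R,5Z)-1-[(tert-butyldimethylsilyl)oxy]-6-methylocta-5,7-dien-2-yn-4-ol | C=C/C(C)=C\[C@@H](O)C#CCO[Si](C)(C)C(C)(C)C | intermediate
7 | sodium cyclic alkoxy(alkenyl)bis(2-methoxyethoxy)alanate of 6 (Al on C2, O of C4 on Al, 5R ring carbon) | C=C/C(C)=C\[C@H]1O[Al-](OCCOC)(OCCOC)C(CO[Si](C)(C)C(C)(C)C)=C1.[Na+] | intermediate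
8 | (2Z,4R,5Z)-1-[(tert-butyldimethylsilyl)oxy]-2-iodo-6-methylocta-2,5,7-trien-4-ol | C=C/C(C)=C\[C@@H](O)/C=C(\I)CO[Si](C)(C)C(C)(C)C | intermediate
9 | (5R)-3-{[(tert-butyldimethylsilyl)oxy]methyl}-5-[(1Z)-2-methylbuta-1,3-dien-1-yl]furan-2(5H)-one | C=C/C(C)=C\[C@H]1OC(=O)C(CO[Si](C)(C)C(C)(C)C)=C1 | intermediate
10 | (5R)-3-(hydroxymethyl)-5-[(1Z)-2-methylbuta-1,3-dien-1-yl]furan-2(5H)-one | C=C/C(C)=C\[C@H]1OC(=O)C(CO)=C1 | intermediate
11 | (5R)-3-(bromomethyl)-5-[(1Z)-2-methylbuta-1,3-dien-1-yl]furan-2(5H)-one | C=C/C(C)=C\[C@H]1OC(=O)C(CBr)=C1 | intermediate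
12 | tert-butyl(but-3-yn-1-yloxy)dimethylsilane | C#CCCO[Si](C)(C)C(C)(C)C | starting material
13 | {(1E)-4-[(tert-butyldimethylsilyl)oxy]-2-methylbut-1-en-1-yl}dimethylalane | C[Al](C)/C=C(\C)CCO[Si](C)(C)C(C)(C)C | intermediate
14 | lithium butyl{(1E)-4-[(tert-butyldimethylsilyl)oxy]-2-methylbut-1-en-1-yl}dimethylalanate | [Li+].CCCC[Al-](C)(C)/C=C(\C)CCO[Si](C)(C)C(C)(C)C | intermediate
15 | (2E)-5-[(tert-butyldimethylsilyl)oxy]-3-methylpent-2-en-1-ol | OC/C=C(\C)CCO[Si](C)(C)C(C)(C)C | intermediate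
16 | [(2R,3R)-3-{2-[(tert-butyldimethylsilyl)oxy]ethyl}-3-methyloxiran-2-yl]methanol | OC[C@H]1O[C@]1(C)CCO[Si](C)(C)C(C)(C)C | intermediate
17 | (2S,3R)-3-{2-[(tert-butyldimethylsilyl)oxy]ethyl}-3-methyloxirane-2-carbaldehyde | O=C[C@H]1O[C@]1(C)CCO[Si](C)(C)C(C)(C)C | intermediate
18 | tert-butyl{2-[(2R,3R)-3-ethenyl-2-methyloxiran-2-yl]ethoxy}dimethylsilane | C=C[C@H]1O[C@]1(C)CCO[Si](C)(C)C(C)(C)C | intermediate
19 | 2-[(2R,3R)-3-ethenyl-2-methyloxiran-2-yl]ethan-1-ol | C=C[C@H]1O[C@]1(C)CCO | intermediate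
20 | [(2R,3R)-3-ethenyl-2-methyloxiran-2-yl]acetaldehyde | C=C[C@H]1O[C@]1(C)CC=O | intermediate
21 | (2E)-2-methylbut-2-en-1-ol | C/C=C(\C)CO | starting material
22 | [(2R,3R)-2,3-dimethyloxiran-2-yl]methanol | OC[C@@]1(C)O[C@@H]1C | intermediate
23 | (2S,3R)-2,3-dimethyloxirane-2-carbaldehyde | O=C[C@@]1(C)O[C@@H]1C | intermediate
24 | (2S,3R)-2,3-dimethyloxirane-2-carboxylic acid | OC(=O)[C@@]1(C)O[C@@H]1C | intermediate
25 | {[(5R)-5-[(1Z)-2-methylbuta-1,3-dien-1-yl]-2-oxo-2,5-dihydrofuran-3-yl]methyl}zinc bromide | C=C/C(C)=C\[C@H]1OC(=O)C(C[Zn]Br)=C1 | intermediate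
26 | (4R,5R)-4-{(1S)-2-[(2R,3R)-3-ethenyl-2-methyloxiran-2-yl]-1-hydroxyethyl}-3-methylidene-5-[(1Z)-2-methylbuta-1,3-dien-1-yl]oxolan-2-one | C=C1C(=O)O[C@H](/C=C(C)\C=C)[C@H]1[C@@H](O)C[C@@]1(C)O[C@@H]1C=C | intermediate
27 | (1R)-2-[(2R,3R)-3-ethenyl-2-methyloxiran-2-yl]-1-{(2R,3R)-4-methylidene-2-[(1Z)-2-methylbuta-1,3-dien-1-yl]-5-oxooxolan-3-yl}ethyl (2S,3R)-2,3-dimethyloxirane-2-carboxylate | C=C1C(=O)O[C@H](/C=C(C)\C=C)[C@H]1[C@H](OC(=O)[C@@]1(C)O[C@@H]1C)C[C@@]1(C)O[C@@H]1C=C | intermediate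
28 | CNP0122107.1 = (1R,6R,7R,8R,10R,2Z,4Z)-1,10-epoxy-8-{[(2S,3R)-2,3-dimethyloxirane-2-carbonyl]oxy}germacra-2,4,11(13)-trien-12,6-olide | C=C1C(=O)O[C@@H]2/C=C(C)\C=C/[C@H]3O[C@]3(C)C[C@@H](OC(=O)[C@@]3(C)O[C@@H]3C)[C@@H]12 | target

**Totals**
Total steps: 18. Longest linear sequence: 10 steps (1 to 28 through steps 1–7 and 16–18).

**Three steps most likely to fail**

Step 18 (macrocyclic metathesis; risks are oligomerisation, a strained ten-membered ring and C2=C3 geometry). The fallback sets out from 26 and moves ring closure ahead of the esterification, so that the cyclisation substrate lacks the bulky C8 ester. Metathesis of 26 with the same class of ruthenium catalyst at high dilution gives the macrocyclic (8S)-hydroxy lactone F1. A Mitsunobu reaction of F1 with 24 (PPh3, diisopropyl azodicarboxylate, toluene) then inverts C8 and acylates it, and the route is rejoined at 28.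

Step 17 (Mitsunobu inversion at a hindered secondary carbinol; risks are low conversion and elimination towards C7). The fallback sets out from 26 and separates activation from displacement. MsCl/Et3N in CH2Cl2 at 0 °C gives the (8S)-mesylate F2 with retention. F2 is then displaced with the caesium salt of 24 (24, Cs2CO3, 18-crown-6, toluene, 70 °C) in an SN2 reaction with inversion, and the route is rejoined at 27.

Step 16 (Barbier coupling; risks are the lability of the β,γ-epoxy aldehyde 20 towards aqueous zinc salts and the C8 selectivity). The fallback sets out from 11 and replaces the in-situ allylzinc by an isolable allylboron reagent. Borylation of 11 (B2pin2, Pd2(dba)3, KOAc, toluene, 50 °C) gives the pinacol allylboronate F3. Thermal allylboration of 20 with F3 in dry toluene at 40–60 °C proceeds through the same chair transition state without water or Lewis-acidic salts. Mild aqueous work-up of the borate ester then rejoins the route at 26.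

Further compounds
F1 | step 18 | (1R,6R,7R,8S,10R,2Z,4Z)-1,10-epoxy-8-hydroxygermacra-2,4,11(13)-trien-12,6-olide | C=C1C(=O)O[C@@H]2/C=C(C)\C=C/[C@H]3O[C@]3(C)C[C@H](O)[C@@H]12
F2 | step 17 | (1S)-2-[(2R,3R)-3-ethenyl-2-methyloxiran-2-yl]-1-{(2R,3S)-4-methylidene-2-[(1Z)-2-methylbuta-1,3-dien-1-yl]-5-oxooxolan-3-yl}ethyl methanesulfonate | C=C1C(=O)O[C@H](/C=C(C)\C=C)[C@H]1[C@@H](OS(C)(=O)=O)C[C@@]1(C)O[C@@H]1C=C
F3 | step 16 | (5R)-5-[(1Z)-2-methylbuta-1,3-dien-1-yl]-3-[(4,4,5,5-tetramethyl-1,3,2-dioxaborolan-2-yl)methyl]furan-2(5H)-one | C=C/C(C)=C\[C@H]1OC(=O)C(CB2OC(C)(C)C(C)(C)O2)=C1
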